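## Retrosynthetic overview

1. Target 26 ⇐ thioester 25 by a last, base-free ketone synthesis with (Z)-propenylboronic acid; 25 ⇐ diol 24 by selective C5 acylation ⇐ acetonide 23.
2. Lactone ring ⇐ cycloheptenone 20: phosphonoacetate tethered on the C6 oxygen, intramolecular Michael addition, then olefination with formaldehyde (cis fusion).
3. Seven-membered carbocycle ⇐ dienone 18 by ring-closing metathesis (C7=C8).
4. C1–C10 bond and both its stereocentres ⇐ Ireland–Claisen rearrangement of ester 11, made from acid fragment 7 (D-mannose pool, supplies C5 and C6) and alcohol fragment 10 (allylsilane, a masked vinyl ketone).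
5. Ring order: carbocycle first (RCM), lactone second (Michael); the Z-enone is installed last.

Atom labels (one assumption): C1 = C(OH), C2 = side-chain C=O, C3=C4 = Z-alkene, C5 = CH–O-isovaleryl, C6 = lactone CH–O, C7 = lactone ring-fusion CH, C8 = CH2, C9 = ring C=O, C10 = CH(CH3), C11–C13 = methylene-lactone carbons; the SMILES is read as (1S,5S,6R,7S,10R) with a cis-fused lactone.

## Route

**Acid fragment**

Step 1
Reactants: 1 2,3:5,6-di-O-isopropylidene-α-D-mannofuranose
Product: 2 2,3:5,6-di-O-isopropylidene-D-mannono-1,4-lactone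
Conditions: TEMPO (10 mol%), PhI(OAc)2, CH2Cl2, rt
Reagents that add atoms: none
Why: Oxoammonium (TEMPO) oxidation of the lactol gives the γ-lactone without touching the acetonides or any stereocentre.

Step 2
Reactants: 2 2,3:5,6-di-O-isopropylidene-D-mannono-1,4-lactone
Product: 3 2,3-O-isopropylidene-D-mannono-1,4-lactone
Conditions: 70% aq. AcOH, 40 °C
Reagents that add atoms: none
Why: Acid-catalysed acetal hydrolysis is much faster for the terminal 5,6-dioxolane than for the ring-fused 2,3-dioxolane.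

Step 3
Reactants: 3 2,3-O-isopropylidene-D-mannono-1,4-lactone
Product: 4 5,6-dideoxy-2,3-O-isopropylidene-D-lyxo-hex-5-enono-1,4-lactone
Conditions: PPh3, I2, imidazole, toluene, 110 °C
Reagents that add atoms: none
Why: Garegg–Samuelsson deoxygenation turns the terminal vicinal diol into the vinyl group (the later C7) and leaves the adjacent C–O stereocentre (later C6) untouched.

Step 4
Reactants: 4 5,6-dideoxy-2,3-O-isopropylidene-D-lyxo-hex-5-enono-1,4-lactone
Product: 7 4-O-(tert-butyldimethylsilyl)-5,6-dideoxy-2,3-O-isopropylidene-D-lyxo-hex-5-enonic acid, via potassium carboxylate 5 (not isolated), via bis-silyl derivative 6 (not isolated)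
Conditions: KOH, THF/H2O, 0 °C; evaporate; tBuMe2SiCl, imidazole, DMF, 35 °C; then K2CO3 (cat.), MeOH/H2O, rt, pH 5 work-up
Reagents that add atoms: potassium hydroxide, [K+].[OH-]; tert-butyldimethylsilyl chloride, CC(C)(C)[Si](C)(C)Cl
Why: Saponification opens the lactone, exhaustive silylation caps the liberated C6 hydroxyl, and selective solvolysis of the labile silyl ester frees the acid; the carboxylate is not enolised.

**Alcohol fragment**

Step 5
Reactants: 8 (E)-but-2-enal
Product: 9 racemic (E)-1-(trimethylsilyl)hex-4-en-3-ol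
Conditions: Me3SiCH2MgCl, Et2O, −78 to 0 °C; aq. NH4Cl
Reagents that add atoms: (trimethylsilyl)methylmagnesium chloride, C[Si](C)(C)C[Mg]Cl
Why: Grignard 1,2-addition to the enal gives the β-hydroxysilane, and the neutral work-up avoids Peterson elimination.

Step 6
Reactants: 9 racemic (E)-1-(trimethylsilyl)hex-4-en-3-ol
Product: 10 (3S,4E)-1-(trimethylsilyl)hex-4-en-3-ol
Conditions: Ti(OiPr)4 (10 mol%), L-(+)-diisopropyl tartrate (15 mol%), tBuOOH (0.6 equiv), 4 Å sieves, CH2Cl2, −20 °C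
Reagents that add atoms: none
Why: In this Sharpless kinetic resolution the (R)-enantiomer is epoxidised much faster with the L-(+)-tartrate catalyst, so the (S)-allylic alcohol is recovered in high ee.

**Fragment union and elaboration**

Step 7
Reactants: 7 4-O-(tert-butyldimethylsilyl)-5,6-dideoxy-2,3-O-isopropylidene-D-lyxo-hex-5-enonic acid; 10 (3S,4E)-1-(trimethylsilyl)hex-4-en-3-ol
Product: 11 (3S,4E)-1-(trimethylsilyl)hex-4-en-3-yl ester of acid 7
Conditions: DCC, DMAP (cat.), CH2Cl2, 0 °C to rt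
Reagents that add atoms: none
Why: Steglich esterification joins the two fragments with retention at the carbinol centre of 10.

Step 8
Reactants: 11 (3S,4E)-1-(trimethylsilyl)hex-4-en-3-yl ester of acid 7
Product: 14 (4S,5S)-5-[(1R)-1-(tert-butyldimethylsilyloxy)prop-2-en-1-yl]-2,2-dimethyl-4-[(2S,3E)-5-(trimethylsilyl)pent-3-en-2-yl]-1,3-dioxolane-4-carboxylic acid, via silyl ketene acetal 12 (not isolated), via trimethylsilyl ester 13 (not isolated)
Conditions: LiN(iPr)2, Me3SiCl/Et3N, THF, −95 °C to rt, then 50 °C; aq. citric acid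
Reagents that add atoms: none
Why: Ireland–Claisen rearrangement of the lithium-chelated ketene acetal (OSiMe3 cis to the dioxolane oxygen) through a chair with CH2SiMe3 equatorial transfers the carbinol chirality of 10 to C10, and the allyl unit enters anti to the C6 side chain, fixing quaternary C1.

Step 9
Reactants: 14 Claisen acid
Product: 15 S-ethyl thioester of acid 14
Conditions: EtSH, DCC, DMAP (cat.), CH2Cl2, 0 °C to rt
Reagents that add atoms: ethanethiol, CCS
Why: Steglich thioesterification stores C2 as an acyl donor that survives all later steps and can be converted into a ketone under neutral conditions.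

Step 10
Reactants: 15 S-ethyl thioester of acid 14
Product: 18 S-ethyl (4S,5S)-5-[(1R)-1-(tert-butyldimethylsilyloxy)prop-2-en-1-yl]-2,2-dimethyl-4-[(2R)-3-oxopent-4-en-2-yl]-1,3-dioxolane-4-carbothioate, via epoxysilane 16 (not isolated), via allylic alcohol 17 (not isolated)
Conditions: mCPBA, CH2Cl2, −20 °C; AcOH (cat.), 0 °C; then Dess–Martin periodinane, rt
Reagents that add atoms: 3-chloroperoxybenzoic acid, OOC(=O)c1cccc(Cl)c1
Why: Prilezhaev epoxidation picks the electron-rich allylsilane, acid-triggered Peterson-type opening gives the transposed C9 allylic alcohol, and Dess–Martin oxidation in the same flask makes the vinyl ketone before the alcohol can lactonise onto the thioester (the C9 stereocentre is erased).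

Step 11
Reactants: 18 vinyl ketone
Product: 19 S-ethyl (3aS,4R,8R,8aS)-8-(tert-butyldimethylsilyloxy)-2,2,4-trimethyl-5-oxo-4,5,8,8a-tetrahydro-3aH-cyclohepta[d][1,3]dioxole-3a-carbothioate
Conditions: second-generation Hoveyda–Grubbs catalyst RuCl2(H2IMes)(=CH-C6H4-2-OiPr) (5 mol%), toluene (0.005 M), 80 °C
Reagents that add atoms: none
Why: Ring-closing metathesis between the C6 vinyl group and the vinyl ketone closes the seven-membered enone (C7=C8) with loss of ethene, the trans-dioxolane pre-organising the two chains.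

Step 12
Reactants: 19 silyloxy cycloheptenone
Product: 20 S-ethyl (3aS,4R,8R,8aS)-8-hydroxy-2,2,4-trimethyl-5-oxo-4,5,8,8a-tetrahydro-3aH-cyclohepta[d][1,3]dioxole-3a-carbothioate
Conditions: HF·pyridine, pyridine, THF, 0 °C to rt
Reagents that add atoms: none
Why: Buffered fluoride desilylation frees the C6 hydroxyl while acetonide, thioester and enone stay intact.

Step 13
Reactants: 20 hydroxy cycloheptenone
Product: 21 C6 diethylphosphonoacetate of 20
Conditions: (EtO)2P(O)CH2CO2H, DCC, DMAP (cat.), CH2Cl2, 0 °C to rt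
Reagents that add atoms: diethylphosphonoacetic acid, CCOP(=O)(CC(=O)O)OCC
Why: Steglich esterification of the only free hydroxyl installs the tethered Michael donor.

Step 14
Reactants: 21 C6 diethylphosphonoacetate of 20
Product: 23 7,8-O-isopropylidene acetal of diol 24 (α-methylene lactone), via phosphonate carbanion 22 (not isolated)
Conditions: KOtBu (1.05 equiv), THF, 0 °C; then (CH2O)n, 0 °C to rt
Reagents that add atoms: formaldehyde (from paraformaldehyde), C=O
Why: The tethered phosphonate anion adds intramolecularly (5-exo Michael) to C7 on the face of the C6 oxygen, setting the cis ring fusion, and the resulting phosphonate carbanion undergoes Horner–Wadsworth–Emmons olefination with formaldehyde.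

Step 15
Reactants: 23 acetonide-protected α-methylene lactone
Product: 24 S-ethyl (3aS,6R,7S,8S,8aR)-7,8-dihydroxy-6-methyl-3-methylidene-2,5-dioxooctahydro-2H-cyclohepta[b]furan-7-carbothioate
Conditions: CF3CO2H/H2O (9:1), CH2Cl2, 0 °C
Reagents that add atoms: none
Why: Acid-catalysed acetal hydrolysis frees the tertiary C1 and secondary C5 hydroxyls; lactone and thioester are stable to aqueous acid.

Step 16
Reactants: 24 diol
Product: 25 S-ethyl (3aS,6R,7S,8S,8aR)-7-hydroxy-6-methyl-3-methylidene-8-(3-methylbutanoyloxy)-2,5-dioxooctahydro-2H-cyclohepta[b]furan-7-carbothioate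
Conditions: (iPrCH2CO)2O, Et3N, DMAP (cat.), CH2Cl2, rt
Reagents that add atoms: 3-methylbutanoic anhydride, CC(C)CC(=O)OC(=O)CC(C)C
Why: DMAP-catalysed acylation takes the secondary C5 hydroxyl only, the tertiary C1 hydroxyl being unreactive.

Step 17
Reactants: 25 isovalerate thioester
Product: 26 (3aS,6R,7S,8S,8aR)-7-[(2Z)-but-2-enoyl]-7-hydroxy-6-methyl-3-methylidene-2,5-dioxooctahydro-2H-cyclohepta[b]furan-8-yl 3-methylbutanoate (CNP0283951.2)
Conditions: (Z)-CH3CH=CHB(OH)2, Pd2(dba)3 (2.5 mol%), tri(2-furyl)phosphine, Cu(O2CC4H3S) (1.5 equiv), THF, 45 °C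
Reagents that add atoms: (Z)-prop-1-en-1-ylboronic acid, C/C=C\B(O)O
Why: Liebeskind–Srogl coupling inserts palladium into the C(O)–S bond and transfers the alkenyl group with retention of Z geometry under base-free conditions that spare the methylene lactone, ketone and ester.

## Compound list

1 | 2,3:5,6-di-O-isopropylidene-α-D-mannofuranose | O[C@@H]1[C@H]2OC(C)(C)O[C@H]2[C@H](O1)[C@H]1COC(C)(C)O1 | starting material
2 | 2,3:5,6-di-O-isopropylidene-D-mannono-1,4-lactone | O=C1[C@H]2OC(C)(C)O[C@H]2[C@H](O1)[C@H]1COC(C)(C)O1 | intermediate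
3 | 2,3-O-isopropylidene-D-mannono-1,4-lactone | O=C1[C@H]2OC(C)(C)O[C@H]2[C@H](O1)[C@H](O)CO | intermediate
4 | 5,6-dideoxy-2,3-O-isopropylidene-D-lyxo-hex-5-enono-1,4-lactone | O=C1[C@H]2OC(C)(C)O[C@H]2[C@H](O1)C=C | intermediate
5 | potassium 5,6-dideoxy-2,3-O-isopropylidene-D-lyxo-hex-5-enonate (free 4-OH; not isolated) | [K+].[O-]C(=O)[C@H]1OC(C)(C)O[C@H]1[C@H](O)C=C | intermediate
6 | tert-butyldimethylsilyl 4-O-(tert-butyldimethylsilyl)-5,6-dideoxy-2,3-O-isopropylidene-D-lyxo-hex-5-enonate (not isolated) | CC(C)(C)[Si](C)(C)OC(=O)[C@H]1OC(C)(C)O[C@H]1[C@H](O[Si](C)(C)C(C)(C)C)C=C | intermediate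
7 | 4-O-(tert-butyldimethylsilyl)-5,6-dideoxy-2,3-O-isopropylidene-D-lyxo-hex-5-enonic acid (acid fragment) | OC(=O)[C@H]1OC(C)(C)O[C@H]1[C@H](O[Si](C)(C)C(C)(C)C)C=C | intermediate
8 | (E)-but-2-enal | C/C=C/C=O | starting material
9 | racemic (E)-1-(trimethylsilyl)hex-4-en-3-ol | C/C=C/C(O)C[Si](C)(C)C | intermediate
10 | (3S,4E)-1-(trimethylsilyl)hex-4-en-3-ol (alcohol fragment) | C/C=C/[C@H](O)C[Si](C)(C)C | intermediate
11 | (3S,4E)-1-(trimethylsilyl)hex-4-en-3-yl 4-O-(tert-butyldimethylsilyl)-5,6-dideoxy-2,3-O-isopropylidene-D-lyxo-hex-5-enonate | C=C[C@@H](O[Si](C)(C)C(C)(C)C)[C@@H]1OC(C)(C)O[C@@H]1C(=O)O[C@H](C[Si](C)(C)C)/C=C/C | intermediate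
12 | trimethylsilyl ketene acetal of 11, OSiMe3 cis to the dioxolane oxygen (not isolated) | C=C[C@@H](O[Si](C)(C)C(C)(C)C)[C@@H]1OC(C)(C)O/C1=C(\O[Si](C)(C)C)O[C@H](C[Si](C)(C)C)/C=C/C | intermediate
13 | trimethylsilyl ester of acid 14 (not isolated) | C[Si](C)(C)OC(=O)[C@]1(OC(C)(C)O[C@H]1[C@H](O[Si](C)(C)C(C)(C)C)C=C)[C@@H](C)/C=C/C[Si](C)(C)C | intermediate
14 | (4S,5S)-5-[(1R)-1-(tert-butyldimethylsilyloxy)prop-2-en-1-yl]-2,2-dimethyl-4-[(2S,3E)-5-(trimethylsilyl)pent-3-en-2-yl]-1,3-dioxolane-4-carboxylic acid | OC(=O)[C@]1(OC(C)(C)O[C@H]1[C@H](O[Si](C)(C)C(C)(C)C)C=C)[C@@H](C)/C=C/C[Si](C)(C)C | intermediate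
15 | S-ethyl thioester of 14 (stereocentres unchanged) | CCSC(=O)[C@]1(OC(C)(C)O[C@H]1[C@H](O[Si](C)(C)C(C)(C)C)C=C)[C@@H](C)/C=C/C[Si](C)(C)C | intermediate
16 | epoxide of the allylsilane double bond of 15 (epoxide diastereomers; not isolated) | CCSC(=O)[C@]1(OC(C)(C)O[C@H]1[C@H](O[Si](C)(C)C(C)(C)C)C=C)[C@@H](C)C1OC1C[Si](C)(C)C | intermediate
17 | S-ethyl (4S,5S)-5-[(1R)-1-(tert-butyldimethylsilyloxy)prop-2-en-1-yl]-4-[(2S)-3-hydroxypent-4-en-2-yl]-2,2-dimethyl-1,3-dioxolane-4-carbothioate (carbinol epimers; not isolated) | CCSC(=O)[C@]1(OC(C)(C)O[C@H]1[C@H](O[Si](C)(C)C(C)(C)C)C=C)[C@@H](C)C(O)C=C | intermediate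
18 | S-ethyl (4S,5S)-5-[(1R)-1-(tert-butyldimethylsilyloxy)prop-2-en-1-yl]-2,2-dimethyl-4-[(2R)-3-oxopent-4-en-2-yl]-1,3-dioxolane-4-carbothioate | CCSC(=O)[C@]1(OC(C)(C)O[C@H]1[C@H](O[Si](C)(C)C(C)(C)C)C=C)[C@@H](C)C(=O)C=C | intermediate
19 | S-ethyl (3aS,4R,8R,8aS)-8-(tert-butyldimethylsilyloxy)-2,2,4-trimethyl-5-oxo-4,5,8,8a-tetrahydro-3aH-cyclohepta[d][1,3]dioxole-3a-carbothioate | CCSC(=O)[C@@]12OC(C)(C)O[C@H]1[C@H](O[Si](C)(C)C(C)(C)C)C=CC(=O)[C@@H]2C | intermediate
20 | S-ethyl (3aS,4R,8R,8aS)-8-hydroxy-2,2,4-trimethyl-5-oxo-4,5,8,8a-tetrahydro-3aH-cyclohepta[d][1,3]dioxole-3a-carbothioate | CCSC(=O)[C@@]12OC(C)(C)O[C@H]1[C@H](O)C=CC(=O)[C@@H]2C | intermediate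
21 | 8-O-[2-(diethoxyphosphoryl)acetyl] derivative of 20 | CCSC(=O)[C@@]12OC(C)(C)O[C@H]1[C@H](OC(=O)CP(=O)(OCC)OCC)C=CC(=O)[C@@H]2C | intermediate
22 | potassium salt of the cis-fused α-(diethoxyphosphoryl) lactone from the Michael addition (not isolated) | CCOP(=O)(OCC)[C-]1C(=O)O[C@@H]2[C@H]1CC(=O)[C@H](C)[C@]3(C(=O)SCC)OC(C)(C)O[C@@H]23.[K+] | intermediate
23 | 7,8-O-isopropylidene acetal of 24 | C=C1C(=O)O[C@@H]2[C@H]1CC(=O)[C@H](C)[C@]3(C(=O)SCC)OC(C)(C)O[C@@H]23 | intermediate
24 | S-ethyl (3aS,6R,7S,8S,8aR)-7,8-dihydroxy-6-methyl-3-methylidene-2,5-dioxooctahydro-2H-cyclohepta[b]furan-7-carbothioate | C=C1C(=O)O[C@@H]2[C@H]1CC(=O)[C@H](C)[C@@](O)(C(=O)SCC)[C@H]2O | intermediate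
25 | S-ethyl (3aS,6R,7S,8S,8aR)-7-hydroxy-6-methyl-3-methylidene-8-(3-methylbutanoyloxy)-2,5-dioxooctahydro-2H-cyclohepta[b]furan-7-carbothioate | C=C1C(=O)O[C@@H]2[C@H]1CC(=O)[C@H](C)[C@@](O)(C(=O)SCC)[C@H]2OC(=O)CC(C)C | intermediate
26 | (3aS,6R,7S,8S,8aR)-7-[(2Z)-but-2-enoyl]-7-hydroxy-6-methyl-3-methylidene-2,5-dioxooctahydro-2H-cyclohepta[b]furan-8-yl 3-methylbutanoate | C=C1C(=O)O[C@@H]2[C@H]1CC(=O)[C@H](C)[C@@](O)(C(=O)/C=C\C)[C@H]2OC(=O)CC(C)C | target

## Step count and risk

Total step count: 17.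
Longest linear sequence: 15 steps (1 to 26 through steps 1–4 and 7–17); the alcohol fragment 10 (steps 5–6) is made in parallel and joined in step 7.

Three steps most likely to fail:

- **Step 8 (Ireland–Claisen).** The ester enolate can lose the dioxolane oxygen by β-elimination, and the C10 configuration depends on clean ketene acetal geometry. The fallback leaves the route at 7 and 10 and makes the C1–C10 bond intermolecularly. Acid 7 is methylated (Me3SiCHN2, MeOH/toluene) to methyl ester F1, and alcohol 10 is converted (ClCO2Me, pyridine) into allylic methyl carbonate F2. The zinc enolate of F1 (LiN(SiMe3)2, ZnCl2, THF, −78 °C) is then allylated with F2 under [Pd(allyl)Cl]2/PPh3 catalysis (Tsuji–Trost; net retention with 1,3-transposition, attack at the methyl-bearing terminus and anti to the C6 side chain) to give methyl ester F3. Saponification (LiOH, THF/H2O) brings the route back at 14.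

- **Step 14 (Michael addition then olefination).** The base may epimerise C10 next to the ring ketone or attack the thioester. The fallback sets out from 20, which is acylated (acryloyl chloride, iPr2NEt, CH2Cl2, −20 °C) to acrylate ester F4. A phosphine-catalysed intramolecular Rauhut–Currier reaction (PMe3, 20 mol%, tBuOH/THF, rt) joins the acrylate α-carbon to C7 on the face of the C6 oxygen and regenerates the exocyclic double bond, returning directly at 23 without stoichiometric base.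

- **Step 17 (Liebeskind–Srogl coupling).** The thioester sits on a fully substituted carbon, so acyl transfer may be slow, and the Z-enone may isomerise. The fallback sets out from 25, which is reduced (Et3SiH, Pd/C, acetone, rt; Fukuyama reduction) to α-hydroxy aldehyde F5. A chemoselective Nozaki–Hiyama–Kishi addition of (Z)-1-iodopropene (CrCl2, NiCl2 cat., DMF, rt) gives Z-allylic alcohol F6 as a carbinol epimer mixture, and Dess–Martin oxidation (NaHCO3, CH2Cl2, 0 °C) returns at 26.

Further compounds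

F1 | step 8 | methyl 4-O-(tert-butyldimethylsilyl)-5,6-dideoxy-2,3-O-isopropylidene-D-lyxo-hex-5-enonate | COC(=O)[C@H]1OC(C)(C)O[C@H]1[C@H](O[Si](C)(C)C(C)(C)C)C=C
F2 | step 8 | methyl (3S,4E)-1-(trimethylsilyl)hex-4-en-3-yl carbonate | C/C=C/[C@H](OC(=O)OC)C[Si](C)(C)C
F3 | step 8 | methyl ester of acid 14 | COC(=O)[C@]1(OC(C)(C)O[C@H]1[C@H](O[Si](C)(C)C(C)(C)C)C=C)[C@@H](C)/C=C/C[Si](C)(C)C
F4 | step 14 | 8-O-acryloyl derivative of 20 | CCSC(=O)[C@@]12OC(C)(C)O[C@H]1[C@H](OC(=O)C=C)C=CC(=O)[C@@H]2C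
F5 | step 17 | (3aS,6R,7S,8S,8aR)-7-formyl-7-hydroxy-6-methyl-3-methylidene-2,5-dioxooctahydro-2H-cyclohepta[b]furan-8-yl 3-methylbutanoate | C=C1C(=O)O[C@@H]2[C@H]1CC(=O)[C@H](C)[C@@](O)(C=O)[C@H]2OC(=O)CC(C)C
F6 | step 17 | (3aS,6R,7R,8S,8aR)-7-hydroxy-7-[(2Z)-1-hydroxybut-2-en-1-yl]-6-methyl-3-methylidene-2,5-dioxooctahydro-2H-cyclohepta[b]furan-8-yl 3-methylbutanoate (carbinol epimers) | C=C1C(=O)O[C@@H]2[C@H]1CC(=O)[C@H](C)[C@@](O)(C(O)/C=C\C)[C@H]2OC(=O)CC(C)C
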